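**Retrosynthetic overview**
1. Target 29 ← tris-silyl ether 28 (fluoride) ← phenol 27, by acid closure of the pyran ring (ring D) from the prenyl group on C4a and the free C8a hydroxyl.
2. The strategy rests on ring C of the chroman (C4a, C5, C6, C7, C8, C8a): oxygen on C7 and C8a in a meta relation, hydrogen on C8 between them, carbon substituents on C4a and C5. This ring is cut into cyclobutenone 18 and triisopropylsiloxyethyne 22 (bonds C8a–C8 and C6–C7, then C4a–C8a by electrocyclisation).
3. 18 ← 2-bromobenzofuran 10 (bromine–lithium exchange) + 3-ethoxy-4-prenylcyclobutenone 15 (ketene–ethoxyethyne [2+2]); 22 ← lithium ethynolate from 3-phenylisoxazole.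
4. 10 ← 2,4,6-trihydroxybenzaldehyde: prenyl ether on O4, Claisen shift to C3, silylation of O4 and O6, dibromo-olefination and copper-catalysed furan closure.
5. Order of ring formation: ring A (benzene ring of the benzofuran) is bought, furan ring B in step 5, ring C in step 10, pyran ring D in step 11.

Key step: step 10

Assumption: 3-phenylisoxazole, 5-methylhex-4-enoic acid, 3-methylbut-2-en-1-ol and ethoxyethyne (hexane solution) are taken as purchasable; the target has no stereocentre, and 5, 15, 17, 18, 24 and 26 are racemic (17 as a diastereomer mixture).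
Abbreviations: TIPS = triisopropylsilyl; TMS = trimethylsilyl; BSA = N,O-bis(trimethylsilyl)acetamide; Ar = 7-(2-methylbut-3-en-2-yl)-4,6-bis(triisopropylsilyloxy)-1-benzofuran-2-yl.

**Step 1**
Reactants: 1 2,4,6-trihydroxybenzaldehyde; 2 3-methylbut-2-en-1-ol
Product: 3 2,6-dihydroxy-4-(3-methylbut-2-enyloxy)benzaldehyde
Conditions: PPh3, DIAD, THF, 0 °C → rt
Reagents that add atoms: none
Why: Mitsunobu etherification should take the most acidic hydroxyl, the one para to the formyl group, because the two ortho hydroxyls are engaged with the carbonyl oxygen, and its neutral conditions avoid C-prenylation of the phloroglucinol nucleus; an ether on this oxygen has the formyl-bearing carbon as its para position, which blocks a para shift of the allyl unit in step 2.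

**Step 2**
Reactants: 3 2,6-dihydroxy-4-(3-methylbut-2-enyloxy)benzaldehyde
Product: 7 2,4,6-trihydroxy-3-(2-methylbut-3-en-2-yl)benzaldehyde, via bis-TMS ether 4 (not isolated), via dienone 5 (not isolated), via tris-TMS ether 6 (not isolated)
Conditions: BSA (4 equiv), PhNEt2, 190 °C, sealed tube; then MeOH, citric acid, rt
Reagents that add atoms: none
Why: Aromatic Claisen rearrangement ([3,3]-sigmatropic shift, then enolisation of dienone 5), in which the two ortho carbons are equivalent by symmetry and the para carbon carries the formyl group, so that only the 3-(1,1-dimethylallyl) product can aromatise, while silylation in the flask keeps the new phenol from adding to the vinyl group or entering the abnormal Claisen pathway and methanolysis then frees the three hydroxyls.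

**Step 3**
Reactants: 7 2,4,6-trihydroxy-3-(2-methylbut-3-en-2-yl)benzaldehyde
Product: 8 2-hydroxy-3-(2-methylbut-3-en-2-yl)-4,6-bis(triisopropylsilyloxy)benzaldehyde
Conditions: TIPSOTf (2.1 equiv), 2,6-lutidine, CH2Cl2, −78 → 0 °C
Reagents that add atoms: triisopropylsilyl trifluoromethanesulfonate (TIPSOTf), CC(C)[Si](OS(=O)(=O)C(F)(F)F)(C(C)C)C(C)C
Why: Silylation of phenols with a silyl triflate, in which the 2-hydroxyl is wedged between the formyl group and the quaternary carbon and held in a hydrogen bond to the carbonyl, so that two equivalents of reagent should go to the 4- and 6-hydroxyls.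

**Step 4**
Reactants: 8 2-hydroxy-3-(2-methylbut-3-en-2-yl)-4,6-bis(triisopropylsilyloxy)benzaldehyde
Product: 9 2-(2,2-dibromoethenyl)-6-(2-methylbut-3-en-2-yl)-3,5-bis(triisopropylsilyloxy)phenol
Conditions: CBr4, PPh3, Et3N, CH2Cl2, 0 °C
Reagents that add atoms: carbon tetrabromide, BrC(Br)(Br)Br
Why: Ramirez dibromo-olefination (first stage of the Corey–Fuchs sequence) converts the aldehyde into the 1,1-dibromoalkene, the amine buffering the hydrogen bromide so that the silyl ethers, the vinyl group and the free phenol are left alone.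

**Step 5**
Reactants: 9 2-(2,2-dibromoethenyl)-6-(2-methylbut-3-en-2-yl)-3,5-bis(triisopropylsilyloxy)phenol
Product: 10 2-bromo-7-(2-methylbut-3-en-2-yl)-4,6-bis(triisopropylsilyloxy)-1-benzofuran
Conditions: CuI (5 mol %), K3PO4, THF, 80 °C
Reagents that add atoms: none
Why: Intramolecular Ullmann-type C–O coupling of the phenoxide with the bromine cis to the arene closes the five-membered furan ring B and leaves the second bromine on C2 as the handle for metalation.

**Step 6**
Reactants: 11 5-methylhex-4-enoic acid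
Product: 12 5-methylhex-4-enoyl chloride
Conditions: (COCl)2, DMF (cat.), CH2Cl2, 0 °C → rt
Reagents that add atoms: oxalyl chloride, O=C(Cl)C(=O)Cl
Why: Standard conversion of a carboxylic acid into its chloride through the chloroiminium species formed from DMF, under which the trisubstituted alkene should not be touched.

**Step 7**
Reactants: 12 5-methylhex-4-enoyl chloride; 13 ethoxyethyne
Product: 15 3-ethoxy-4-(3-methylbut-2-enyl)cyclobut-2-en-1-one, via ketene 14 (not isolated)
Conditions: 13 (3 equiv), Et3N, Et2O, rt, slow addition of 12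
Reagents that add atoms: none
Why: Dehydrochlorination gives monoalkylketene 14, which should undergo [2+2] cycloaddition with the electron-rich alkyne faster than it dimerises when the chloride is added slowly to an excess of 13, the ketene carbonyl carbon bonding to the unsubstituted alkyne carbon so that ethoxy sits on C3 and the prenyl group on C4.

**Step 8**
Reactants: 10 2-bromo-7-(2-methylbut-3-en-2-yl)-4,6-bis(triisopropylsilyloxy)-1-benzofuran; 15 3-ethoxy-4-(3-methylbut-2-enyl)cyclobut-2-en-1-one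
Product: 18 3-[7-(2-methylbut-3-en-2-yl)-4,6-bis(triisopropylsilyloxy)-1-benzofuran-2-yl]-4-(3-methylbut-2-enyl)cyclobut-2-en-1-one, via aryllithium 16 (not isolated), via lithium alkoxide 17 (not isolated)
Conditions: n-BuLi, THF, −78 °C; 15, −78 °C; then 1 M HCl, 0 °C → rt
Reagents that add atoms: water, O
Why: Bromine–lithium exchange gives the 2-lithiobenzofuran, which adds to the carbonyl of the vinylogous ester, and acid hydrolysis of adduct 17 with loss of ethanol transposes the carbonyl (Stork–Danheiser type sequence, the usual route from 3-ethoxycyclobutenones to 3-substituted cyclobutenones), the prenyl-bearing C4 lying between both functional carbons so that it ends next to the new carbonyl.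

**Step 9**
Reactants: 19 3-phenyl-1,2-oxazole
Product: 22 triisopropylsiloxyethyne, via 5-lithioisoxazole 20 (not isolated), via lithium ethynolate 21 (not isolated)
Conditions: n-BuLi, THF, −78 °C; then TIPSOTf, −78 → 0 °C
Reagents that add atoms: triisopropylsilyl trifluoromethanesulfonate (TIPSOTf), CC(C)[Si](OS(=O)(=O)C(F)(F)F)(C(C)C)C(C)C
Why: Deprotonation of a 3-aryl-1,2-oxazole at C5 triggers cycloreversion into the nitrile and the lithium ynolate (the route to ynolates from 5-unsubstituted isoxazoles), and the bulky silyl triflate is expected to silylate the ynolate at oxygen, as bulky silyl electrophiles do with other ynolates.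

**Step 10**
Reactants: 18 3-[7-(2-methylbut-3-en-2-yl)-4,6-bis(triisopropylsilyloxy)-1-benzofuran-2-yl]-4-(3-methylbut-2-enyl)cyclobut-2-en-1-one; 22 triisopropylsiloxyethyne
Product: 27 3-[7-(2-methylbut-3-en-2-yl)-4,6-bis(triisopropylsilyloxy)-1-benzofuran-2-yl]-2-(3-methylbut-2-enyl)-5-(triisopropylsilyloxy)phenol, via vinylketene 23 (not isolated), via vinylcyclobutenone 24 (not isolated), via dienylketene 25 (not isolated), via cyclohexadienone 26 (not isolated)
Conditions: 22 (2 equiv), toluene, 80 °C → 100 °C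
Reagents that add atoms: none
Why: Heating opens cyclobutenone 18 by four-electron electrocyclic cleavage of its C1–C4 bond to vinylketene 23, the siloxyalkyne adds across the ketene C=C in a [2+2] cycloaddition to give 24, four-electron opening of 24 gives dienylketene 25, and six-electron electrocyclisation to dienone 26 followed by enolisation gives phenol 27. This is the Danheiser benzannulation of a cyclobutenone with a siloxyalkyne, known to give resorcinol mono-silyl ethers. Ring C is closed as a six-membered carbocycle by the disrotatory electrocyclisation, which re-forms the C4a–C8a bond after the cycloaddition has made C8a–C8 and C6–C7. No stereocentre is set, because the sp3 ring carbons of 18, 24 and 26 all end as aromatic carbons. The step needs the regiochemistry of the ketene–alkyne cycloaddition, and the polarisation of the siloxyalkyne secures it: its unsubstituted nucleophilic carbon bonds to the electrophilic ketene carbonyl carbon, so that the ketene oxygen becomes the free C8a hydroxyl next to the prenyl-bearing C4a, the benzofuranyl group sits on C5, the silyloxy group on C7 and hydrogen on C8. The ring openings are reversible, so only the dienylketene geometry able to cyclise is drained, and the excess of alkyne should keep the vinylketene from dimerising.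

**Step 11**
Reactants: 27 3-[7-(2-methylbut-3-en-2-yl)-4,6-bis(triisopropylsilyloxy)-1-benzofuran-2-yl]-2-(3-methylbut-2-enyl)-5-(triisopropylsilyloxy)phenol
Product: 28 2-[2,2-dimethyl-7-(triisopropylsilyloxy)-3,4-dihydro-2H-chromen-5-yl]-7-(2-methylbut-3-en-2-yl)-4,6-bis(triisopropylsilyloxy)-1-benzofuran
Conditions: Amberlyst 15, CH2Cl2, rt
Reagents that add atoms: none
Why: Acid-catalysed intramolecular hydroalkoxylation, in which Markovnikov protonation of the trisubstituted alkene gives a tertiary cation that the only free hydroxyl captures in a six-membered closure to the 2,2-dimethylchroman (ring D), while the monosubstituted vinyl group would give only a secondary cation and has no free hydroxyl beside it.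

**Step 12**
Reactants: 28 2-[2,2-dimethyl-7-(triisopropylsilyloxy)-3,4-dihydro-2H-chromen-5-yl]-7-(2-methylbut-3-en-2-yl)-4,6-bis(triisopropylsilyloxy)-1-benzofuran
Product: 29 2-(7-hydroxy-2,2-dimethyl-3,4-dihydro-2H-chromen-5-yl)-7-(2-methylbut-3-en-2-yl)-1-benzofuran-4,6-diol
Conditions: TBAF (3.3 equiv), AcOH (3.3 equiv), THF, 0 °C
Reagents that add atoms: none
Why: Fluoride cleaves the three aryl silyl ethers, and the acetic acid buffer keeps the electron-rich polyphenol from standing as an oxidisable phenoxide while the 1,1-dimethylallyl group and the chroman are inert to these conditions.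

**Compound list**
1 | 2,4,6-trihydroxybenzaldehyde | O=Cc1c(O)cc(O)cc1O | starting material
2 | 3-methylbut-2-en-1-ol | CC(C)=CCO | starting material
3 | 2,6-dihydroxy-4-(3-methylbut-2-enyloxy)benzaldehyde | O=Cc1c(O)cc(OCC=C(C)C)cc1O | intermediate
4 | 4-(3-methylbut-2-enyloxy)-2,6-bis(trimethylsilyloxy)benzaldehyde (not isolated) | O=Cc1c(O[Si](C)(C)C)cc(OCC=C(C)C)cc1O[Si](C)(C)C | intermediate
5 | 3-(2-methylbut-3-en-2-yl)-4-oxo-2,6-bis(trimethylsilyloxy)cyclohexa-1,5-diene-1-carbaldehyde (racemic, not isolated) | O=CC1=C(O[Si](C)(C)C)C(C(C)(C)C=C)C(=O)C=C1O[Si](C)(C)C | intermediate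
6 | 3-(2-methylbut-3-en-2-yl)-2,4,6-tris(trimethylsilyloxy)benzaldehyde (not isolated) | O=Cc1c(O[Si](C)(C)C)cc(O[Si](C)(C)C)c(C(C)(C)C=C)c1O[Si](C)(C)C | intermediate
7 | 2,4,6-trihydroxy-3-(2-methylbut-3-en-2-yl)benzaldehyde | O=Cc1c(O)cc(O)c(C(C)(C)C=C)c1O | intermediate
8 | 2-hydroxy-3-(2-methylbut-3-en-2-yl)-4,6-bis(triisopropylsilyloxy)benzaldehyde | O=Cc1c(O)c(C(C)(C)C=C)c(O[Si](C(C)C)(C(C)C)C(C)C)cc1O[Si](C(C)C)(C(C)C)C(C)C | intermediate
9 | 2-(2,2-dibromoethenyl)-6-(2-methylbut-3-en-2-yl)-3,5-bis(triisopropylsilyloxy)phenol | BrC(Br)=Cc1c(O)c(C(C)(C)C=C)c(O[Si](C(C)C)(C(C)C)C(C)C)cc1O[Si](C(C)C)(C(C)C)C(C)C | intermediate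
10 | 2-bromo-7-(2-methylbut-3-en-2-yl)-4,6-bis(triisopropylsilyloxy)-1-benzofuran | Brc1cc2c(O[Si](C(C)C)(C(C)C)C(C)C)cc(O[Si](C(C)C)(C(C)C)C(C)C)c(C(C)(C)C=C)c2o1 | intermediate
11 | 5-methylhex-4-enoic acid | CC(C)=CCCC(=O)O | starting material
12 | 5-methylhex-4-enoyl chloride | CC(C)=CCCC(=O)Cl | intermediate
13 | ethoxyethyne | C#COCC | starting material
14 | 5-methylhexa-1,4-dien-1-one, the (3-methylbut-2-enyl)ketene (not isolated) | O=C=CCC=C(C)C | intermediate
15 | 3-ethoxy-4-(3-methylbut-2-enyl)cyclobut-2-en-1-one (racemic) | CCOC1=CC(=O)C1CC=C(C)C | intermediate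
16 | [7-(2-methylbut-3-en-2-yl)-4,6-bis(triisopropylsilyloxy)-1-benzofuran-2-yl]lithium (not isolated) | [Li]c1cc2c(O[Si](C(C)C)(C(C)C)C(C)C)cc(O[Si](C(C)C)(C(C)C)C(C)C)c(C(C)(C)C=C)c2o1 | intermediate
17 | lithium 1-Ar-3-ethoxy-4-(3-methylbut-2-enyl)cyclobut-2-en-1-olate (diastereomer mixture, not isolated) | [Li]OC1(c2cc3c(O[Si](C(C)C)(C(C)C)C(C)C)cc(O[Si](C(C)C)(C(C)C)C(C)C)c(C(C)(C)C=C)c3o2)C=C(OCC)C1CC=C(C)C | intermediate
18 | 3-[7-(2-methylbut-3-en-2-yl)-4,6-bis(triisopropylsilyloxy)-1-benzofuran-2-yl]-4-(3-methylbut-2-enyl)cyclobut-2-en-1-one (racemic) | O=C1C=C(c2cc3c(O[Si](C(C)C)(C(C)C)C(C)C)cc(O[Si](C(C)C)(C(C)C)C(C)C)c(C(C)(C)C=C)c3o2)C1CC=C(C)C | intermediate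
19 | 3-phenyl-1,2-oxazole (3-phenylisoxazole) | c1ccc(cc1)-c1ccon1 | starting material
20 | (3-phenyl-1,2-oxazol-5-yl)lithium (not isolated) | [Li]c1cc(-c2ccccc2)no1 | intermediate
21 | lithium ethynolate (not isolated) | [Li]OC#C | intermediate
22 | triisopropylsiloxyethyne | C#CO[Si](C(C)C)(C(C)C)C(C)C | intermediate
23 | (3Z)-3-Ar-7-methylocta-1,3,6-trien-1-one, prenyl group trans to the ketene carbon (not isolated) | O=C=C/C(c1cc2c(O[Si](C(C)C)(C(C)C)C(C)C)cc(O[Si](C(C)C)(C(C)C)C(C)C)c(C(C)(C)C=C)c2o1)=C/CC=C(C)C | intermediate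
24 | 4-[(1Z)-1-Ar-5-methylhexa-1,4-dienyl]-3-(triisopropylsilyloxy)cyclobut-2-en-1-one (racemic, not isolated) | O=C1C=C(O[Si](C(C)C)(C(C)C)C(C)C)C1/C(c3cc4c(O[Si](C(C)C)(C(C)C)C(C)C)cc(O[Si](C(C)C)(C(C)C)C(C)C)c(C(C)(C)C=C)c4o3)=C/CC=C(C)C | intermediate
25 | (3E,5Z)-5-Ar-9-methyl-3-(triisopropylsilyloxy)deca-1,3,5,8-tetraen-1-one (not isolated) | O=C=C/C(O[Si](C(C)C)(C(C)C)C(C)C)=C\C(c3cc4c(O[Si](C(C)C)(C(C)C)C(C)C)cc(O[Si](C(C)C)(C(C)C)C(C)C)c(C(C)(C)C=C)c4o3)=C\CC=C(C)C | intermediate
26 | 5-Ar-6-(3-methylbut-2-enyl)-3-(triisopropylsilyloxy)cyclohexa-2,4-dien-1-one (racemic, not isolated) | O=C1C=C(O[Si](C(C)C)(C(C)C)C(C)C)C=C(c3cc4c(O[Si](C(C)C)(C(C)C)C(C)C)cc(O[Si](C(C)C)(C(C)C)C(C)C)c(C(C)(C)C=C)c4o3)C1CC=C(C)C | intermediate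
27 | 3-[7-(2-methylbut-3-en-2-yl)-4,6-bis(triisopropylsilyloxy)-1-benzofuran-2-yl]-2-(3-methylbut-2-enyl)-5-(triisopropylsilyloxy)phenol | C=CC(C)(C)c1c(O[Si](C(C)C)(C(C)C)C(C)C)cc(O[Si](C(C)C)(C(C)C)C(C)C)c2cc(-c3cc(O[Si](C(C)C)(C(C)C)C(C)C)cc(O)c3CC=C(C)C)oc12 | intermediate
28 | 2-[2,2-dimethyl-7-(triisopropylsilyloxy)-3,4-dihydro-2H-chromen-5-yl]-7-(2-methylbut-3-en-2-yl)-4,6-bis(triisopropylsilyloxy)-1-benzofuran | C=CC(C)(C)c1c(O[Si](C(C)C)(C(C)C)C(C)C)cc(O[Si](C(C)C)(C(C)C)C(C)C)c2cc(-c3cc(O[Si](C(C)C)(C(C)C)C(C)C)cc4c3CCC(C)(C)O4)oc12 | intermediate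
29 | 2-(7-hydroxy-2,2-dimethyl-3,4-dihydro-2H-chromen-5-yl)-7-(2-methylbut-3-en-2-yl)-1-benzofuran-4,6-diol (CNP0300714.0) | C=CC(C)(C)c1c(O)cc(O)c2cc(-c3cc(O)cc4c3CCC(C)(C)O4)oc12 | target

**Step count and risk**
Total steps: 12. Longest linear sequence: 9 steps (steps 1, 2, 3, 4, 5, 8, 10, 11, 12).

Steps most likely to fail:

1. Step 10. The vinylketene may be lost to dimerisation, the product phenol may be acylated by the ketene, or the siloxyalkyne may isomerise to the silylketene before it is consumed. The fallback brings ring C in ready-made and joins it to ring B by cross-coupling, setting out from 10 and returning at 28. 5-Bromobenzene-1,3-diol and isoprene over Amberlyst 15 should give 5-bromo-2,2-dimethyl-3,4-dihydro-2H-chromen-7-ol F1, the isomer from alkylation between the two hydroxyls being removed by chromatography. TIPSCl and imidazole then give 5-bromo-2,2-dimethyl-7-(triisopropylsilyloxy)-3,4-dihydro-2H-chromene F2. Miyaura borylation (B2pin2, KOAc, Pd(dppf)Cl2, dioxane, 80 °C) gives 2-[2,2-dimethyl-7-(triisopropylsilyloxy)-3,4-dihydro-2H-chromen-5-yl]-4,4,5,5-tetramethyl-1,3,2-dioxaborolane F3. Suzuki–Miyaura coupling of F3 with bromobenzofuran 10 (Pd(OAc)2, SPhos, K3PO4, toluene, 80 °C) gives 28.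

2. Step 9. Silylation of the ynolate may go to carbon, the base may attack the benzonitrile that is released, or the terminal siloxyalkyne may undergo a 1,3-silyl shift during purification. The fallback uses a C-silylated alkyne, setting out from 18 and returning at 28. Ethynyltrimethylsilane is lithiated (n-BuLi, THF, −78 °C), the acetylide is oxidised with LiOOt-Bu to the silyl ynolate, and TIPSOTf silylates it at oxygen to give 1-(triisopropylsilyloxy)-2-(trimethylsilyl)ethyne F4. Benzannulation of F4 with 18 under the conditions of step 10 should give 3-Ar-2-(3-methylbut-2-enyl)-5-(triisopropylsilyloxy)-6-(trimethylsilyl)phenol F5. Trifluoroacetic acid in CH2Cl2 at 0 °C should then remove the aryl silane by ipso-protonation and close the pyran ring in the same operation, giving 28.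

3. Step 2. The allyl unit may migrate on to the formyl-bearing para carbon with loss of the formyl group, or trapping may be incomplete so that the new phenol adds to the vinyl group. The fallback moves the rearrangement to the benzofuran stage, where the para carbon is the ring-fusion atom C3a; it sets out from 3 and returns at 10. One equivalent of TIPSCl with imidazole should give 2-hydroxy-4-(3-methylbut-2-enyloxy)-6-(triisopropylsilyloxy)benzaldehyde F6. The conditions of steps 4 and 5 then give 2-(2,2-dibromoethenyl)-5-(3-methylbut-2-enyloxy)-3-(triisopropylsilyloxy)phenol F7 and 2-bromo-6-(3-methylbut-2-enyloxy)-4-(triisopropylsilyloxy)-1-benzofuran F8. Claisen rearrangement with BSA in PhNEt2 is expected at C7, because the C6–C7 bond has the greater double-bond character and the silyloxy group on C4 shields C5, and gives 2-bromo-7-(2-methylbut-3-en-2-yl)-4-(triisopropylsilyloxy)-6-(trimethylsilyloxy)-1-benzofuran F9. Methanolysis gives 2-bromo-7-(2-methylbut-3-en-2-yl)-4-(triisopropylsilyloxy)-1-benzofuran-6-ol F10, and TIPSOTf with 2,6-lutidine gives 10.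

**Further compounds**
F1 | step 10 | 5-bromo-2,2-dimethyl-3,4-dihydro-2H-chromen-7-ol | CC1(C)CCc2c(Br)cc(O)cc2O1
F2 | step 10 | 5-bromo-2,2-dimethyl-7-(triisopropylsilyloxy)-3,4-dihydro-2H-chromene | CC1(C)CCc2c(Br)cc(O[Si](C(C)C)(C(C)C)C(C)C)cc2O1
F3 | step 10 | 2-[2,2-dimethyl-7-(triisopropylsilyloxy)-3,4-dihydro-2H-chromen-5-yl]-4,4,5,5-tetramethyl-1,3,2-dioxaborolane | CC1(C)CCc2c(B3OC(C)(C)C(C)(C)O3)cc(O[Si](C(C)C)(C(C)C)C(C)C)cc2O1
F4 | step 9 | 1-(triisopropylsilyloxy)-2-(trimethylsilyl)ethyne | C[Si](C)(C)C#CO[Si](C(C)C)(C(C)C)C(C)C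
F5 | step 9 | 3-[7-(2-methylbut-3-en-2-yl)-4,6-bis(triisopropylsilyloxy)-1-benzofuran-2-yl]-2-(3-methylbut-2-enyl)-5-(triisopropylsilyloxy)-6-(trimethylsilyl)phenol | C=CC(C)(C)c1c(O[Si](C(C)C)(C(C)C)C(C)C)cc(O[Si](C(C)C)(C(C)C)C(C)C)c2cc(-c3cc(O[Si](C(C)C)(C(C)C)C(C)C)c([Si](C)(C)C)c(O)c3CC=C(C)C)oc12
F6 | step 2 | 2-hydroxy-4-(3-methylbut-2-enyloxy)-6-(triisopropylsilyloxy)benzaldehyde | O=Cc1c(O)cc(OCC=C(C)C)cc1O[Si](C(C)C)(C(C)C)C(C)C
F7 | step 2 | 2-(2,2-dibromoethenyl)-5-(3-methylbut-2-enyloxy)-3-(triisopropylsilyloxy)phenol | BrC(Br)=Cc1c(O)cc(OCC=C(C)C)cc1O[Si](C(C)C)(C(C)C)C(C)C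
F8 | step 2 | 2-bromo-6-(3-methylbut-2-enyloxy)-4-(triisopropylsilyloxy)-1-benzofuran | Brc1cc2c(O[Si](C(C)C)(C(C)C)C(C)C)cc(OCC=C(C)C)cc2o1
F9 | step 2 | 2-bromo-7-(2-methylbut-3-en-2-yl)-4-(triisopropylsilyloxy)-6-(trimethylsilyloxy)-1-benzofuran | Brc1cc2c(O[Si](C(C)C)(C(C)C)C(C)C)cc(O[Si](C)(C)C)c(C(C)(C)C=C)c2o1
F10 | step 2 | 2-bromo-7-(2-methylbut-3-en-2-yl)-4-(triisopropylsilyloxy)-1-benzofuran-6-ol | Brc1cc2c(O[Si](C(C)C)(C(C)C)C(C)C)cc(O)c(C(C)(C)C=C)c2o1
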